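Colleterpenol is numbered around the ring: C14 is the ring CH, C1 its CH2 neighbour allylic to C2=C3, C15 the carbinol carbon. The 14-membered carbocycle is disconnected at C9–C10, the CH2–CH= bond of the C10=C11 olefin, remote from the C14/C15 stereodiad. Because C9 is homoallylic to C6=C7, a terminal C6=C7–C8=C9 diene is its latent form: 9-BBN hydroboration and intramolecular B-alkyl Suzuki coupling with a C10 (E)-alkenyl iodide close the ring in one operation and give the free alcohol directly. The open-chain precursor comes from (2S,3S)-2,3-epoxyfarnesol, whose anti opening at C14 sets both stereocentres, and a trienyl iodide joined at C1–C2.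

Key step: step 12

Remarks on the chemistry:
- Methyls sit on C3, C7, C11 and C15; the side chain runs C16–C23 with olefins C18=C19 and C22=C23. The target is (14R,15S).
- Pent-4-yn-1-ol, (2E,6E)-farnesol, 4-bromo-1-(trimethylsilyl)but-1-yne and the reagents named are taken as commercial.
- The hindered tertiary alcohol is assumed to bind Me3Al or 9-BBN at most as an O-bound species that aqueous work-up releases.

Step 1
Reactants: 1 pent-4-yn-1-ol
Product: 3 (E)-5-iodo-4-methylpent-4-en-1-ol, via alkenylalane 2 (not isolated)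
Conditions: Me3Al, Cp2ZrCl2 (cat.), CH2Cl2, 0 °C to rt; then I2, THF, −30 °C; aq. K2CO3
Reagents that add atoms: trimethylaluminium C[Al](C)C; iodine [I][I]
Why: Zirconium-catalysed syn methylalumination of the terminal alkyne (Negishi carboalumination) places CH3 on the internal carbon and aluminium on the terminal one, and iodinolysis with retention should give the (E)-iodoalkene that becomes C2=C3.

Step 2
Reactants: 3 (E)-5-iodo-4-methylpent-4-en-1-ol
Product: 4 (E)-5-iodo-4-methylpent-4-enal
Conditions: Dess–Martin periodinane, NaHCO3, CH2Cl2, 0 °C to rt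
Reagents that add atoms: none
Why: Dess–Martin oxidation should convert the primary alcohol into the aldehyde under buffered conditions that leave the alkenyl iodide untouched.

Step 3
Reactants: 4 (E)-5-iodo-4-methylpent-4-enal
Product: 5 (2E,6E)-7-iodo-2,6-dimethylhepta-2,6-dienal
Conditions: Ph3P=C(CH3)CHO, toluene, 90 °C
Reagents that add atoms: 2-(triphenylphosphoranylidene)propanal CC(C=O)=P(c1ccccc1)(c1ccccc1)c1ccccc1
Why: Wittig olefination with the stabilised formyl ylide should give the (E)-2-methyl enal, which installs the C6=C7 trisubstituted olefin with the geometry typical of stabilised ylides.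

Step 4
Reactants: 5 (2E,6E)-7-iodo-2,6-dimethylhepta-2,6-dienal
Product: 6 (1E,5E)-1-iodo-2,6-dimethylocta-1,5,7-triene
Conditions: Ph3PCH3Br, KHMDS, THF, −78 °C to 0 °C
Reagents that add atoms: methylenetriphenylphosphorane C=P(c1ccccc1)(c1ccccc1)c1ccccc1 (made in the flask from methyltriphenylphosphonium bromide and KHMDS)
Why: Wittig methylenation of the enal should give the terminal 1,3-diene (C8=C9) without touching the alkenyl iodide or either olefin geometry.

Step 5
Reactants: 7 (2E,6E)-farnesol
Product: 8 (2S,3S)-2,3-epoxyfarnesol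
Conditions: Ti(OiPr)4 (cat.), L-(+)-diethyl tartrate (cat.), t-BuOOH, 4 Å MS, CH2Cl2, −20 °C
Reagents that add atoms: tert-butyl hydroperoxide CC(C)(C)OO
Why: Katsuki–Sharpless asymmetric epoxidation acts only on the allylic 2,3-olefin, and with L-(+)-tartrate oxygen is delivered to the face that gives the (2S,3S)-epoxide, which fixes C15 as S and defines the face of attack at C14.

Step 6
Reactants: 8 (2S,3S)-2,3-epoxyfarnesol; 9 4-bromo-1-(trimethylsilyl)but-1-yne
Product: 11 (2R,3S,6E)-3,7,11-trimethyl-2-[4-(trimethylsilyl)but-3-yn-1-yl]dodeca-6,10-diene-1,3-diol, via Grignard reagent 10 (not isolated)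
Conditions: 9, Mg, THF; then CuBr·SMe2 (cat.), 8, THF, −40 °C to 0 °C
Reagents that add atoms: none
Why: Copper-catalysed Grignard opening of a 2,3-epoxy alcohol: the fully substituted C3 is closed to SN2 attack, so the cuprate should attack the secondary C2 (future C14) anti to the epoxide oxygen, and this inversion sets 14R while C15 keeps its C–O bond and its S configuration.

Step 7
Reactants: 11 the 1,3-diol
Product: 12 (5S,6S,9E)-5-(iodomethyl)-6,10,14-trimethyl-1-(trimethylsilyl)pentadeca-9,13-dien-1-yn-6-ol
Conditions: I2, PPh3, imidazole, CH2Cl2, 0 °C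
Reagents that add atoms: iodine [I][I]
Why: Appel-type iodination should activate only the primary hydroxyl, the tertiary alcohol being too hindered to form the oxyphosphonium ion; no stereocentre is touched (the descriptor at C14 changes only because iodine raises the priority of C1).

Step 8
Reactants: 12 the primary iodide
Product: 13 triethylsilyl ether of 12
Conditions: TESOTf, 2,6-lutidine, CH2Cl2, −78 °C to 0 °C
Reagents that add atoms: triethylsilyl trifluoromethanesulfonate CC[Si](CC)(CC)OS(=O)(=O)C(F)(F)F
Why: Silylation with the reactive triflate masks the tertiary alcohol so that no alkoxide sits 1,3 to the carbanion generated in the next step.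

Step 9
Reactants: 13 the silyl-protected iodide; 6 (1E,5E)-1-iodo-2,6-dimethylocta-1,5,7-triene
Product: 16 (3E,7E,10R,11S,14E)-3,7,11,15,19-pentamethyl-11-[(triethylsilyl)oxy]-10-[4-(trimethylsilyl)but-3-yn-1-yl]icosa-1,3,7,14,18-pentaene, via alkyllithium 14 (not isolated), via lithium borate 15 (not isolated)
Conditions: t-BuLi (2.1 equiv), Et2O, −78 °C; B-methoxy-9-BBN, THF, −78 °C to rt; then 6, Pd(dppf)Cl2 (cat.), AsPh3, aq. K3PO4, DMF, rt
Reagents that add atoms: none
Why: B-alkyl Suzuki–Miyaura coupling: iodine–lithium exchange and capture by B-methoxy-9-BBN give a borate that transmetalates to the alkenylpalladium iodide formed from 6, so that C1–C2 should form with retention of the (E) geometry at C2=C3.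

Step 10
Reactants: 16 the coupled silyl ether
Product: 17 (3E,7E,10R,11S,14E)-10-(but-3-yn-1-yl)-3,7,11,15,19-pentamethylicosa-1,3,7,14,18-pentaen-11-ol
Conditions: TBAF, THF, 0 °C to rt
Reagents that add atoms: none
Why: Fluoride should cleave both the alkynyl C–Si bond and the tertiary O–Si bond in one operation, giving the terminal alkyne and the free carbinol.

Step 11
Reactants: 17 the alkynol
Product: 19 (3E,7E,10R,11S,14E)-10-[(3E)-4-iodo-3-methylbut-3-en-1-yl]-3,7,11,15,19-pentamethylicosa-1,3,7,14,18-pentaen-11-ol, via alkenylalane 18 (not isolated)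
Conditions: Me3Al, Cp2ZrCl2 (cat.), H2O (1 equiv), CH2Cl2, −25 °C; then I2, THF, −30 °C; aq. K2CO3
Reagents that add atoms: trimethylaluminium C[Al](C)C; iodine [I][I]
Why: Water-accelerated Negishi carboalumination at low temperature should engage only the terminal alkyne, not the trisubstituted olefins or the conjugated diene, and syn addition followed by iodinolysis with retention should give the (E)-C10=C11 alkenyl iodide.

Step 12
Reactants: 19 the seco alkenyl iodide
Product: 21 colleterpenol, via B-alkyl-9-BBN 20 (not isolated)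
Conditions: 9-BBN (2.5 equiv), THF, 0 °C to rt; then slow addition to Pd(dppf)Cl2 (20 mol %), AsPh3, Cs2CO3, DMF/THF/H2O, 50 °C, about 1 mM
Reagents that add atoms: none
Why: 9-BBN should add only to the monosubstituted C8=C9 terminus of the diene with boron at C9, leaving the four trisubstituted olefins and the alkenyl iodide untouched; zerovalent palladium then inserts into the C10–I bond, the base-activated C9 borate transmetalates, and reductive elimination forms C9–C10 with retention of the (E) geometry at C10=C11. The closest known reaction type is the intramolecular B-alkyl Suzuki–Miyaura macrocyclisation. The 14-membered carbocycle is closed end to end by reductive elimination from a 15-membered palladacycle, with the C10=C11 double bond inside the ring. No stereocentre is created: C14 and C15 are untouched and the alkene geometry is inherited from 19. The step needs chemo- and regioselective hydroboration, which the substitution pattern of the diene secures, and ring closure over oligomerisation, which slow addition at high dilution and the three (E)-trisubstituted olefins that restrict chain conformations should favour. The dppf ligand is chosen to suppress beta-hydride elimination from the alkylpalladium intermediate.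

Compound list
1 | pent-4-yn-1-ol | C#CCCCO | starting material
2 | alkenylalane from 1 (O–AlMe2 and C–AlMe2) | C[Al](C)OCCC/C(C)=C/[Al](C)C | intermediate
3 | (E)-5-iodo-4-methylpent-4-en-1-ol | OCCC/C(C)=C/I | intermediate
4 | (E)-5-iodo-4-methylpent-4-enal | O=CCC/C(C)=C/I | intermediate
5 | (2E,6E)-7-iodo-2,6-dimethylhepta-2,6-dienal | O=C/C(C)=C/CC/C(C)=C/I | intermediate
6 | (1E,5E)-1-iodo-2,6-dimethylocta-1,5,7-triene | C=C/C(C)=C/CC/C(C)=C/I | intermediate
7 | (2E,6E)-farnesol | CC(C)=CCC/C(C)=C/CC/C(C)=C/CO | starting material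
8 | (2S,3S)-2,3-epoxyfarnesol | CC(C)=CCC/C(C)=C/CC[C@]1(C)O[C@H]1CO | intermediate
9 | 4-bromo-1-(trimethylsilyl)but-1-yne | BrCCC#C[Si](C)(C)C | starting material
10 | [4-(trimethylsilyl)but-3-yn-1-yl]magnesium bromide | C[Si](C)(C)C#CCC[Mg]Br | intermediate
11 | (2R,3S,6E)-3,7,11-trimethyl-2-[4-(trimethylsilyl)but-3-yn-1-yl]dodeca-6,10-diene-1,3-diol | CC(C)=CCC/C(C)=C/CC[C@](C)(O)[C@H](CCC#C[Si](C)(C)C)CO | intermediate
12 | (5S,6S,9E)-5-(iodomethyl)-6,10,14-trimethyl-1-(trimethylsilyl)pentadeca-9,13-dien-1-yn-6-ol | CC(C)=CCC/C(C)=C/CC[C@](C)(O)[C@H](CCC#C[Si](C)(C)C)CI | intermediate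
13 | triethyl{[(5S,6S,9E)-5-(iodomethyl)-6,10,14-trimethyl-1-(trimethylsilyl)pentadeca-9,13-dien-1-yn-6-yl]oxy}silane | CC(C)=CCC/C(C)=C/CC[C@](C)(O[Si](CC)(CC)CC)[C@H](CCC#C[Si](C)(C)C)CI | intermediate
14 | primary alkyllithium from 13 (lithium on C1) | CC(C)=CCC/C(C)=C/CC[C@](C)(O[Si](CC)(CC)CC)[C@H](CCC#C[Si](C)(C)C)C[Li] | intermediate
15 | lithium B-alkyl-B-methoxy-9-borabicyclo[3.3.1]nonane borate from 14 | CC(C)=CCC/C(C)=C/CC[C@](C)(O[Si](CC)(CC)CC)[C@H](CCC#C[Si](C)(C)C)C[B-]1(OC)C2CCCC1CCC2.[Li+] | intermediate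
16 | (3E,7E,10R,11S,14E)-3,7,11,15,19-pentamethyl-11-[(triethylsilyl)oxy]-10-[4-(trimethylsilyl)but-3-yn-1-yl]icosa-1,3,7,14,18-pentaene | CC(C)=CCC/C(C)=C/CC[C@](C)(O[Si](CC)(CC)CC)[C@H](CCC#C[Si](C)(C)C)C/C=C(\C)CC/C=C(\C)C=C | intermediate
17 | (3E,7E,10R,11S,14E)-10-(but-3-yn-1-yl)-3,7,11,15,19-pentamethylicosa-1,3,7,14,18-pentaen-11-ol | CC(C)=CCC/C(C)=C/CC[C@](C)(O)[C@H](CCC#C)C/C=C(\C)CC/C=C(\C)C=C | intermediate
18 | alkenylalane from 17 (O–AlMe2 and C10–AlMe2) | CC(C)=CCC/C(C)=C/CC[C@](C)(O[Al](C)C)[C@H](CC/C(C)=C/[Al](C)C)C/C=C(\C)CC/C=C(\C)C=C | intermediate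
19 | (3E,7E,10R,11S,14E)-10-[(3E)-4-iodo-3-methylbut-3-en-1-yl]-3,7,11,15,19-pentamethylicosa-1,3,7,14,18-pentaen-11-ol | CC(C)=CCC/C(C)=C/CC[C@](C)(O)[C@H](CC/C(C)=C/I)C/C=C(\C)CC/C=C(\C)C=C | intermediate
20 | B-alkyl-9-BBN from 19 (boron on C9) | CC(C)=CCC/C(C)=C/CC[C@](C)(O)[C@H](CC/C(C)=C/I)C/C=C(\C)CC/C=C(\C)CCB1C2CCCC1CCC2 | intermediate
21 | colleterpenol, (14R,15S) | CC(C)=CCC/C(C)=C/CC[C@](C)(O)[C@H]1C/C=C(\C)CC/C=C(\C)CC/C=C(\C)CC1 | target

Total step count: 12 (steps 1–4 for iodide 6, steps 5–8 for iodide 13, steps 9–12 after their union).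
Longest linear sequence: 8 steps (farnesol 7 to colleterpenol 21, steps 5–12).

Steps most likely to fail

Step 12. At the dilution needed for ring closure, transmetalation of the alkylborane may be slower than protodeboronation, dehalogenation or intermolecular coupling, so that reduced open-chain material or oligomers form instead of the ring. The fallback sets out from 19 and comes back at 21, closing the same C9–C10 bond by carbonyl addition. Hydroboration of the diene terminus of 19 with 9-BBN and oxidative work-up (NaBO3) would give primary alcohol F1, and Dess–Martin oxidation would give aldehyde F2. Intramolecular Nozaki–Hiyama–Kishi coupling (CrCl2, NiCl2 cat., DMSO/THF, high dilution) should add the C10 alkenylchromium to the C9 aldehyde and give macrocyclic allylic alcohol F3 as a mixture at C9, which is of no consequence. The secondary hydroxyl alone is converted into methyl carbonate F4 (ClCO2Me, pyridine). Palladium-catalysed hydride displacement (Pd(PPh3)4, LiBHEt3, THF) should then deliver hydride to the less substituted C9 terminus of the allyl complex, keeping the (E)-C10=C11 olefin and giving 21.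

Step 6. SN2 attack at the epoxide carbon next to the fully substituted C15 may be slow, so that magnesium-assisted opening at the tertiary carbon, halohydrin formation or elimination to an allylic alcohol could take over. The fallback sets out from 8 and comes back at 11, using a far more nucleophilic reagent and building the arm stepwise. Allylmagnesium chloride (THF, −20 °C) should open 8 at C14 with inversion to give allyl diol F5, which is protected as acetonide F6 (2,2-dimethoxypropane, PPTS). 9-BBN then NaOH/H2O2 should hydroborate only the monosubstituted alkene to give primary alcohol F7, and Dess–Martin oxidation gives aldehyde F8. Ohira–Bestmann homologation (K2CO3, MeOH) gives terminal alkyne F9, n-BuLi/TMSCl gives silylalkyne F10, and aqueous acetic acid removes the acetonide to return 11.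

Step 9. The alkyllithium may undergo silyl migration from oxygen to carbon or internal proton transfer before it is trapped, and the hindered borate may transmetalate sluggishly, leading to reduced alkane and unreacted 6. The fallback sets out from 13 (with 6) and comes back at 16 without any organolithium. Direct insertion of zinc dust (LiCl, THF, 40 °C) into the primary C–I bond of 13 would give alkylzinc iodide F11, which should undergo Negishi coupling with 6 (Pd(dppf)Cl2, THF/DMA) to give 16.

Further compounds
F1 | step 12 | (3E,7E,10R,11S,14E)-10-[(3E)-4-iodo-3-methylbut-3-en-1-yl]-3,7,11,15,19-pentamethylicosa-3,7,14,18-tetraene-1,11-diol | CC(C)=CCC/C(C)=C/CC[C@](C)(O)[C@H](CC/C(C)=C/I)C/C=C(\C)CC/C=C(\C)CCO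
F2 | step 12 | C9 aldehyde corresponding to F1 | CC(C)=CCC/C(C)=C/CC[C@](C)(O)[C@H](CC/C(C)=C/I)C/C=C(\C)CC/C=C(\C)CC=O
F3 | step 12 | 9-hydroxycolleterpenol (mixture at C9) | CC(C)=CCC/C(C)=C/CC[C@](C)(O)[C@H]1C/C=C(\C)CC/C=C(\C)CC(O)/C=C(\C)CC1
F4 | step 12 | 9-O-(methoxycarbonyl) derivative of F3 | CC(C)=CCC/C(C)=C/CC[C@](C)(O)[C@H]1C/C=C(\C)CC/C=C(\C)CC(OC(=O)OC)/C=C(\C)CC1
F5 | step 6 | (2R,3S,6E)-3,7,11-trimethyl-2-(prop-2-en-1-yl)dodeca-6,10-diene-1,3-diol | CC(C)=CCC/C(C)=C/CC[C@](C)(O)[C@H](CC=C)CO
F6 | step 6 | (4S,5R)-4-[(3E)-4,8-dimethylnona-3,7-dien-1-yl]-2,2,4-trimethyl-5-(prop-2-en-1-yl)-1,3-dioxane | CC(C)=CCC/C(C)=C/CC[C@]1(C)OC(C)(C)OC[C@H]1CC=C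
F7 | step 6 | 3-[(4S,5R)-4-[(3E)-4,8-dimethylnona-3,7-dien-1-yl]-2,2,4-trimethyl-1,3-dioxan-5-yl]propan-1-ol | CC(C)=CCC/C(C)=C/CC[C@]1(C)OC(C)(C)OC[C@H]1CCCO
F8 | step 6 | aldehyde corresponding to F7 | CC(C)=CCC/C(C)=C/CC[C@]1(C)OC(C)(C)OC[C@H]1CCC=O
F9 | step 6 | (4S,5R)-5-(but-3-yn-1-yl) acetonide | CC(C)=CCC/C(C)=C/CC[C@]1(C)OC(C)(C)OC[C@H]1CCC#C
F10 | step 6 | acetonide of diol 11 | CC(C)=CCC/C(C)=C/CC[C@]1(C)OC(C)(C)OC[C@H]1CCC#C[Si](C)(C)C
F11 | step 9 | alkylzinc iodide from 13 (zinc on C1) | CC(C)=CCC/C(C)=C/CC[C@](C)(O[Si](CC)(CC)CC)[C@H](CCC#C[Si](C)(C)C)C[Zn]I
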